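## Structural features

The target 22 is an acyclic C17 chain, numbered here C1–C12 with methyl groups on C3, C7 and C11 and a vinyl group on C3. C1 is the carbonyl carbon of a 2,4-dihydroxyphenyl ketone, and the benzene ring, joined through the C1–aryl bond, is the only ring. C9 is a second ketone, conjugated with the dimethyl-substituted C10=C11 alkene and at the same time β,γ to the E-configured trisubstituted C6=C7 alkene. The only stereocentre is the all-carbon quaternary C3 (R), which carries methyl, vinyl, C2 and C4. It has no stereogenic neighbour, so its configuration must come from a catalyst or reagent and cannot be raised later by separating diastereomers. The fragile sites are the C8 methylene (flanked by the C9 carbonyl and the C6=C7 alkene, so base or strong acid would pull the alkene into conjugation), the enone as a Michael acceptor, the free resorcinol, and three alkenes that exclude hydrogenation, ozonolysis and strong electrophiles late in the route. The real difficulty is twofold: enantioselective construction of C3, and joining C8 to C9 with E geometry at C6=C7 without exposing the skipped enone to base. The key step uses the fact that the C9 oxygen is homoallylic to C6=C7 and allylic to C10=C11. That is the pattern left by a [2,3] shift of a prenyl ether sitting on the C6 oxygen of an isopropenyl carbinol, so the C8–C9 bond and the alkene arise together at the alcohol oxidation level.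

## Logic of the disconnections

22 ⇒ 21. The two phenolic O–H bonds are traced back to methoxymethyl ethers. The cut is made there because the aryl–metal addition and the oxidation before it need masked phenols. Nothing is gained in skeleton, but the last step becomes a pure deprotection. The demand is that the acid used must not isomerise the C6=C7 bond or add solvent to the enone.

21 ⇒ 20. Both carbonyls (C1 and C9) are taken back to carbinols. This lets one oxidation make both ketones, and no ketone or acidic C8 methylene exists while organolithium reagents are in use. The demand is a neutral, non-enolising oxidant that works on a benzylic and an allylic carbinol alike.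

20 ⇒ 16 + 19, and 19 ⇒ 18 ⇒ 17. The C1–aryl bond is cut. This separates the whole arene from the chain and reduces the chain to an aldehyde. The demand is that metalation places the metal at the former C–Br carbon (halogen–metal exchange, not ortho-deprotonation between the two ethers), and that an extra equivalent of the nucleophile absorbs the free C9 hydroxyl.

16 ⇒ 15 ⇒ 14. These are oxidation-level and protecting-group changes at C1 only (the C1–H of the primary carbinol, then the O–Si bond). The gain is that C1 travels through the strongly basic steps as an inert silyl ether. The demand is an oxidant that takes the primary hydroxyl and leaves the secondary allylic C9 hydroxyl.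

14 ⇒ 12 (through 13). The C8–C9 bond is cut and the C6–O bond restored, with the alkene moved from C6=C7 to C7=C8. This removes five carbons as a simple prenyl unit and replaces a trisubstituted E-alkene by an isopropenyl group. The demand on the forward step is lithiation at the prenyl O–CH2, a [2,3] and not a [1,2] shift, and E geometry.

12 ⇒ 10 + 11. The C6–O–C9 ether bond is cut on the C9 side. This returns a commercial allylic bromide and a secondary allylic alcohol. The demand is O-alkylation without SN2′ attack.

10 ⇒ 9 ⇒ 8. The C6–O bond is removed, first as an allylic transposition of an epoxide, then as the epoxide oxygen itself. This reduces the oxygenated chain end to a plain dimethyl-substituted alkene. The demands are epoxidation of the trisubstituted alkene only, and proton removal from a C7 methyl group, not from C5.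

8 ⇒ 5 + 7, and 7 ⇒ 6. The C3–C4 bond is cut with allylic transposition, so the vinyl group and the quaternary centre disappear into an achiral E-allylic chloride and an achiral alkylborane. This is the greatest simplification of the route, since it removes the only stereocentre. The demand is γ-selective, enantioselective substitution under catalyst control.

5 ⇒ 4 ⇒ 2 (through 3) ⇒ 1. The C–Cl bond, the C–CH2OH bond, the C3–CH3 bond and the O–Si bond are cut in turn, leading to a four-carbon alkynol. The demand is syn, regioselective methyl–metal addition across the alkyne so that the E geometry of the allylic chloride is secure.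

## Other disconnections considered

Alternative 1: The cut is again C3–C4 with allylic transposition, but on an allylic chloride A2 that already carries the aryl ketone as a 2-aryl-1,3-dithiane. In the forward step the alkylborane 7 and A2 couple under CuCl, a DTBM-SEGPHOS-type bisphosphine and KOMe at the γ-carbon to give A1.
- In its favour: the arene and the C1 oxidation level are in place early, so the late aryllithium addition and the chemoselective oxidation of a primary alcohol are not needed. On that point it is better than the chosen plan.
- Against it: two thioether sulfurs can bind the copper catalyst. The bulky 2-aryl-dithianyl group sits one carbon from the γ-carbon under attack and may lower both γ-selectivity and enantioselection. The dithiane must be removed at the end with electrophilic or oxidative reagents in the presence of three alkenes and an electron-rich arene. A1 also still lacks C9–C12, so the C8–C9 bond must still be made afterwards.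
- Comparison: the chosen plan runs the same catalytic reaction on 5, where the flanking group is a slim silyloxyethyl chain, so the mechanism is equal and the substrate easier. Step economy is about equal: three late steps are saved, but dithiane formation, alkylation and removal are added.

Alternative 2: The cut is the C5–C6 bond between an sp3 carbon and the alkene carbon. In the forward step the redox-active ester A4 and the E-alkenyl iodide A5 are joined by constant-current reduction with NiCl2(dme) and 2,2′-bipyridine. The ester loses CO2 and the C5 radical is captured by the nickel–alkenyl species to give A3.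
- In its favour: two fragments of similar size are joined late. The E geometry of C6=C7 is fixed in A5 by syn-carbometalation and iodination of an alkyne and should be carried over unchanged. On geometric control it is better than the chosen plan, which relies on a conformational preference. The longest linear sequence should be equal or shorter.
- Against it: A4 needs the quaternary centre with two differentiated arms (aroylmethyl and carboxyethyl), so the enantioselective problem remains and becomes harder. The aryl ketone of A4 can be reduced at the cathode, and the N-acyloxyphthalimide is sensitive to nucleophiles. A5 needs its own multistep synthesis. Desilylation, oxidation and MOM removal still follow.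
- Comparison: the total step count should be higher, and the radical–nickel mechanism is less tolerant of the ketone than the anionic shift of the chosen plan, where no carbonyl is present.

Alternative 3: The cut is the C2–C3 bond. In the forward step, heating the α-silyl allyl 1-arylvinyl ether A7 causes a [3,3] shift through a chair with the silyl group equatorial. This gives A6, with the C1 ketone, the quaternary centre and an E-vinylsilane formed together.
- In its favour: the configuration of C3 comes by stereospecific transfer from a secondary α-silyl carbinol, which is accessible by asymmetric reduction of an acylsilane, and no metal catalyst is needed in the bond-forming step. On reliability of stereocontrol at C3 it is equal to or better than the catalytic coupling of the chosen plan.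
- Against it: A7 is hard to make. It is a 1-arylvinyl ether of a hindered α-silyl alcohol, for example by methylenation of the aryl ester with Cp2TiMe2, and the alkoxide is at risk of silyl migration from carbon to oxygen. The vinylsilane of A6 must be protodesilylated with acid beside a trisubstituted alkene and an electron-rich arene. The aryl ketone is then present through all later chain building, including the strongly basic C8–C9 construction, and would need protection.
- Comparison: the route should be clearly longer and its functional-group order is less favourable, although its stereochemical mechanism is the more predictable one.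

Key step: step 8

Remark on the chemistry: the copper–bisphosphine catalyst in step 4 is used as the enantiomer that delivers 3R.

## Route

Step 1
Reactants: 1 but-3-yn-1-ol
Product: 2 (but-3-yn-1-yloxy)triisopropylsilane
Conditions: TIPSCl, imidazole, CH2Cl2, 0 °C → rt
Reagents that add atoms: triisopropylsilyl chloride, CC(C)[Si](Cl)(C(C)C)C(C)C
Why: Standard silylation of a primary alcohol; the bulky TIPS ether is chosen because it must survive Me3Al, KOMe, an aluminium amide, NaH and n-BuLi before its planned removal in step 9.

Step 2
Reactants: 2 (but-3-yn-1-yloxy)triisopropylsilane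
Product: 4 (E)-3-methyl-5-(triisopropylsilyloxy)pent-2-en-1-ol, via alkenyldimethylalane 3 (not isolated)
Conditions: Me3Al, Cp2ZrCl2 (20 mol %), CH2Cl2, 0 °C → rt; then n-BuLi, THF, −30 °C; (CH2O)n, → rt; H2O
Reagents that add atoms: trimethylaluminium, C[Al](C)C; formaldehyde (from paraformaldehyde), C=O
Why: Zirconium-catalysed carboalumination (Negishi) adds methyl and aluminium syn across the terminal alkyne with methyl on the internal carbon, which fixes the E-trisubstituted alkene. The derived alanate adds to formaldehyde with retention of geometry to give the allylic alcohol.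

Step 3
Reactants: 4 (E)-3-methyl-5-(triisopropylsilyloxy)pent-2-en-1-ol
Product: 5 (E)-[(5-chloro-3-methylpent-3-en-1-yl)oxy]triisopropylsilane
Conditions: MsCl, LiCl, 2,4,6-collidine, DMF, 0 °C
Reagents that add atoms: lithium chloride, [Li+].[Cl-]
Why: Mesylation with in situ SN2 displacement by chloride converts a primary allylic alcohol into the chloride without allylic transposition or loss of alkene geometry; the conditions are buffered, so the silyl ether is safe.

Step 4
Reactants: 6 4-methylpenta-1,3-diene; 5 (E)-[(5-chloro-3-methylpent-3-en-1-yl)oxy]triisopropylsilane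
Product: 8 (R)-[(3,7-dimethyl-3-vinyloct-6-en-1-yl)oxy]triisopropylsilane, via B-(4-methylpent-3-enyl)-9-BBN 7 (not isolated)
Conditions: 6, (9-BBN)2, THF, 0 → 60 °C; then 5, CuCl (10 mol %), DTBM-SEGPHOS (11 mol %; ligand enantiomer chosen for (R)-8), KOMe, 1,4-dioxane, 25 °C
Reagents that add atoms: none
Why: 9-BBN hydroborates the monosubstituted end of the diene at the terminal carbon. The methoxyborate formed with KOMe passes the alkyl group to a chiral monovalent copper–bisphosphine complex, which substitutes the chloride at the γ-carbon (copper-catalysed enantioselective allyl–alkyl coupling of alkylboranes with γ,γ-disubstituted primary allylic chlorides). This forms C3–C4, the vinyl group and the quaternary centre, whose configuration is set by catalyst-controlled selection between the two faces of the E-alkene.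

Step 5
Reactants: 8 (R)-[(3,7-dimethyl-3-vinyloct-6-en-1-yl)oxy]triisopropylsilane
Product: 9 {[(3R)-6,7-epoxy-3,7-dimethyl-3-vinyloctyl]oxy}triisopropylsilane (both C6 epimers)
Conditions: mCPBA, NaHCO3, CH2Cl2, −10 → 0 °C
Reagents that add atoms: 3-chloroperoxybenzoic acid, OOC(=O)c1cccc(Cl)c1
Why: Prilezhaev epoxidation is much faster at the electron-rich trisubstituted alkene than at the monosubstituted vinyl group on the quaternary carbon. The remote C3 centre gives no facial bias, and none is needed because C6 becomes sp2 in step 8.

Step 6
Reactants: 9 {[(3R)-6,7-epoxy-3,7-dimethyl-3-vinyloctyl]oxy}triisopropylsilane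
Product: 10 (3R)-3,7-dimethyl-1-(triisopropylsilyloxy)-3-vinyloct-7-en-6-ol (both C6 epimers)
Conditions: Et2Al(TMP) (from Et2AlCl and lithium 2,2,6,6-tetramethylpiperidide), toluene, 0 °C; H2O
Reagents that add atoms: none
Why: Base-promoted isomerisation of a trisubstituted epoxide to an allylic alcohol: aluminium binds the oxygen and the hindered amide removes a proton from a C7 methyl group as the tertiary C7–O bond breaks. This leaves the hydroxyl on C6 and a C7=C8 isopropenyl group; the silyl ether and vinyl group are inert.

Step 7
Reactants: 10 (3R)-3,7-dimethyl-1-(triisopropylsilyloxy)-3-vinyloct-7-en-6-ol; 11 prenyl bromide (1-bromo-3-methylbut-2-ene)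
Product: 12 {[(3R)-3,7-dimethyl-6-(3-methylbut-2-en-1-yloxy)-3-vinyloct-7-en-1-yl]oxy}triisopropylsilane (both C6 epimers)
Conditions: NaH, n-Bu4NI (cat.), THF/DMF, 0 °C → rt
Reagents that add atoms: none
Why: Williamson etherification; the sodium alkoxide attacks the primary allylic bromide by SN2, which is favoured over SN2′ at the dimethyl-substituted terminus, and gives the bis-allylic ether needed for the rearrangement.

Step 8
Reactants: 12 {[(3R)-3,7-dimethyl-6-(3-methylbut-2-en-1-yloxy)-3-vinyloct-7-en-1-yl]oxy}triisopropylsilane
Product: 14 (3R,6E)-3,7,11-trimethyl-1-(triisopropylsilyloxy)-3-vinyldodeca-6,10-dien-9-ol (both C9 epimers), via α-lithiated prenyl ether 13 (not isolated)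
Conditions: n-BuLi, THF, −78 → −25 °C; then H2O
Reagents that add atoms: none
Why: n-BuLi removes a proton from the prenyl O–CH2 group, the only primary α-oxygenated allylic position; the C6–H is more substituted and shielded by the C5 chain and the isopropenyl group, and no other site is comparably acidic. The resulting α-oxyallyl carbanion 13 rearranges suprafacially through a five-membered envelope transition state in a concerted six-electron [2,3]-Wittig shift: C9 bonds to the isopropenyl terminus C8 while the C6–O bond breaks and the C6=C7 π bond forms. The closest known reaction type is the [2,3]-Wittig rearrangement of unsymmetrical bis-allylic ethers of secondary 2-methylallylic alcohols to trisubstituted homoallylic alcohols, the same shift that converts diprenyl ether into artemisia alcohol. No ring is closed and no stereocentre is retained: C6 becomes sp2, so both C6 epimers of 12 converge, and the C9 carbinol is formed as an epimer mixture that step 13 erases. E geometry is expected because the C5 chain takes the pseudo-equatorial position on the envelope; in the pseudo-axial alternative it would run into the 2-methylprop-1-enyl group on the carbanion carbon. That substituent on the carbanion carbon is what separates this case from the tin–lithium exchange variant, where a 2-methyl group on the allyl unit favours the Z-alkene. Preference for the [2,3] over the [1,2] shift needs low temperature, since the [1,2] path goes through a higher-lying radical-pair dissociation; warming therefore stops near −25 °C. The TIPS ether, the vinyl group and the quaternary centre are inert to the base.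

Step 9
Reactants: 14 (3R,6E)-3,7,11-trimethyl-1-(triisopropylsilyloxy)-3-vinyldodeca-6,10-dien-9-ol
Product: 15 (3R,6E)-3,7,11-trimethyl-3-vinyldodeca-6,10-diene-1,9-diol (both C9 epimers)
Conditions: TBAF, THF, rt
Reagents that add atoms: none
Why: Fluoride-driven cleavage of the Si–O bond frees the primary hydroxyl; no base-sensitive group is present at this stage.

Step 10
Reactants: 15 (3R,6E)-3,7,11-trimethyl-3-vinyldodeca-6,10-diene-1,9-diol
Product: 16 (3R,6E)-9-hydroxy-3,7,11-trimethyl-3-vinyldodeca-6,10-dienal (both C9 epimers)
Conditions: TEMPO (10 mol %), PhI(OAc)2, CH2Cl2, 0 °C → rt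
Reagents that add atoms: none
Why: Oxoammonium-mediated oxidation is highly sensitive to steric hindrance and should take the unhindered primary hydroxyl ahead of the secondary C9 carbinol, which is flanked by a trisubstituted alkene and a branched methylene. Without water the oxidation stops at the aldehyde and leaves the alkenes alone.

Step 11
Reactants: 17 4-bromoresorcinol (4-bromobenzene-1,3-diol)
Product: 18 1-bromo-2,4-bis(methoxymethoxy)benzene
Conditions: MOMCl, i-Pr2NEt, CH2Cl2, 0 °C → rt
Reagents that add atoms: chloromethyl methyl ether, COCCl
Why: O-alkylation of both phenols gives acetal ethers that tolerate organolithium reagents, stabilise the ortho-lithiated arene by chelation, and are removable at the end.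

Step 12
Reactants: 18 1-bromo-2,4-bis(methoxymethoxy)benzene; 16 (3R,6E)-9-hydroxy-3,7,11-trimethyl-3-vinyldodeca-6,10-dienal
Product: 20 (3R,6E)-1-[2,4-bis(methoxymethoxy)phenyl]-3,7,11-trimethyl-3-vinyldodeca-6,10-diene-1,9-diol (C1/C9 epimer mixture), via 2,4-bis(methoxymethoxy)phenyllithium 19 (not isolated)
Conditions: 18 (2.6 equiv), n-BuLi (2.5 equiv), THF, −78 °C; then 16, −78 → −40 °C; H2O
Reagents that add atoms: none
Why: Bromine–lithium exchange is faster than deprotonation between the two ethers and so fixes lithium at the former C–Br carbon, which gives the 2,4-substitution pattern. One equivalent of 19 is consumed by the C9 hydroxyl and the next adds to the aldehyde (1,2-addition of an aryllithium). The new C1 carbinol centre is uncontrolled and is erased in step 13.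

Step 13
Reactants: 20 (3R,6E)-1-[2,4-bis(methoxymethoxy)phenyl]-3,7,11-trimethyl-3-vinyldodeca-6,10-diene-1,9-diol
Product: 21 (3R,6E)-1-[2,4-bis(methoxymethoxy)phenyl]-3,7,11-trimethyl-3-vinyldodeca-6,10-diene-1,9-dione
Conditions: Dess–Martin periodinane, NaHCO3, CH2Cl2, 0 °C → rt
Reagents that add atoms: none
Why: Dess–Martin oxidation converts the benzylic and the allylic secondary carbinol into ketones in one operation under buffered, non-basic conditions, so the C8 methylene between C9=O and C6=C7 is not enolised and the alkene stays out of conjugation.

Step 14
Reactants: 21 (3R,6E)-1-[2,4-bis(methoxymethoxy)phenyl]-3,7,11-trimethyl-3-vinyldodeca-6,10-diene-1,9-dione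
Product: 22 (3R,6E)-1-(2,4-dihydroxyphenyl)-3,7,11-trimethyl-3-vinyldodeca-6,10-diene-1,9-dione (target)
Conditions: HCl (2 M aq.), MeOH, rt
Reagents that add atoms: none
Why: Acid-catalysed acetal exchange with methanol removes both MOM groups; the ortho ether is activated by the neighbouring carbonyl and the para ether follows. Dilute acid at room temperature is chosen so that the quaternary centre (not enolisable), the alkenes and the skipped enone are left as they are.

## Compound list

1 | but-3-yn-1-ol | C#CCCO | starting material
2 | (but-3-yn-1-yloxy)triisopropylsilane | C#CCCO[Si](C(C)C)(C(C)C)C(C)C | intermediate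
3 | (E)-dimethyl[2-methyl-4-(triisopropylsilyloxy)but-1-en-1-yl]alane | C/C(CCO[Si](C(C)C)(C(C)C)C(C)C)=C\[Al](C)C | intermediate (not isolated)
4 | (E)-3-methyl-5-(triisopropylsilyloxy)pent-2-en-1-ol | C/C(CCO[Si](C(C)C)(C(C)C)C(C)C)=C\CO | intermediate
5 | (E)-[(5-chloro-3-methylpent-3-en-1-yl)oxy]triisopropylsilane | C/C(CCO[Si](C(C)C)(C(C)C)C(C)C)=C\CCl | intermediate
6 | 4-methylpenta-1,3-diene | C=CC=C(C)C | starting material
7 | 9-(4-methylpent-3-en-1-yl)-9-borabicyclo[3.3.1]nonane | CC(C)=CCCB1C2CCCC1CCC2 | intermediate (not isolated)
8 | (R)-[(3,7-dimethyl-3-vinyloct-6-en-1-yl)oxy]triisopropylsilane | C=C[C@](C)(CCC=C(C)C)CCO[Si](C(C)C)(C(C)C)C(C)C | intermediate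
9 | {[(3R)-6,7-epoxy-3,7-dimethyl-3-vinyloctyl]oxy}triisopropylsilane, both C6 epimers | C=C[C@](C)(CCC1OC1(C)C)CCO[Si](C(C)C)(C(C)C)C(C)C | intermediate
10 | (3R)-3,7-dimethyl-1-(triisopropylsilyloxy)-3-vinyloct-7-en-6-ol, both C6 epimers | C=C[C@](C)(CCC(O)C(C)=C)CCO[Si](C(C)C)(C(C)C)C(C)C | intermediate
11 | prenyl bromide (1-bromo-3-methylbut-2-ene) | CC(C)=CCBr | starting material
12 | {[(3R)-3,7-dimethyl-6-(3-methylbut-2-en-1-yloxy)-3-vinyloct-7-en-1-yl]oxy}triisopropylsilane, both C6 epimers | C=C[C@](C)(CCC(OCC=C(C)C)C(C)=C)CCO[Si](C(C)C)(C(C)C)C(C)C | intermediate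
13 | α-lithiated prenyl ether of 12 (lithium on the prenyl O–CH carbon) | C=C[C@](C)(CCC(OC([Li])C=C(C)C)C(C)=C)CCO[Si](C(C)C)(C(C)C)C(C)C | intermediate (not isolated)
14 | (3R,6E)-3,7,11-trimethyl-1-(triisopropylsilyloxy)-3-vinyldodeca-6,10-dien-9-ol, both C9 epimers | C=C[C@](C)(CC/C=C(\C)CC(O)C=C(C)C)CCO[Si](C(C)C)(C(C)C)C(C)C | intermediate
15 | (3R,6E)-3,7,11-trimethyl-3-vinyldodeca-6,10-diene-1,9-diol, both C9 epimers | C=C[C@](C)(CC/C=C(\C)CC(O)C=C(C)C)CCO | intermediate
16 | (3R,6E)-9-hydroxy-3,7,11-trimethyl-3-vinyldodeca-6,10-dienal, both C9 epimers | C=C[C@](C)(CC/C=C(\C)CC(O)C=C(C)C)CC=O | intermediate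
17 | 4-bromoresorcinol (4-bromobenzene-1,3-diol) | Oc1ccc(Br)c(O)c1 | starting material
18 | 1-bromo-2,4-bis(methoxymethoxy)benzene | COCOc1ccc(Br)c(OCOC)c1 | intermediate
19 | 2,4-bis(methoxymethoxy)phenyllithium | [Li]c1ccc(OCOC)cc1OCOC | intermediate (not isolated)
20 | (3R,6E)-1-[2,4-bis(methoxymethoxy)phenyl]-3,7,11-trimethyl-3-vinyldodeca-6,10-diene-1,9-diol, C1/C9 epimer mixture | C=C[C@](C)(CC/C=C(\C)CC(O)C=C(C)C)CC(O)c1ccc(OCOC)cc1OCOC | intermediate
21 | (3R,6E)-1-[2,4-bis(methoxymethoxy)phenyl]-3,7,11-trimethyl-3-vinyldodeca-6,10-diene-1,9-dione | C=C[C@](C)(CC/C=C(\C)CC(=O)C=C(C)C)CC(=O)c1ccc(OCOC)cc1OCOC | intermediate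
22 | (3R,6E)-1-(2,4-dihydroxyphenyl)-3,7,11-trimethyl-3-vinyldodeca-6,10-diene-1,9-dione | C=C[C@](C)(CC/C=C(\C)CC(=O)C=C(C)C)CC(=O)c1ccc(O)cc1O | target

## Step count and least certain steps

Total: 14 steps. Longest linear sequence: 13 steps (steps 1–10 and 12–14, from 1); step 11 is a one-step branch that joins at step 12.

Step 8 (key step). The most likely failure is loss of geometric control. Allylic 1,2-strain between the C7 methyl group and a pseudo-equatorial C5 chain may make the envelope with the chain pseudo-axial competitive, which would lead to the Z-alkene. A [1,2] shift on warming or lithiation at C6 could also intrude. The fallback sets out from 8 and returns at 14, building the same C8–C9 bond with reversed polarity: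
- Catalytic SeO2 with t-BuOOH oxidises the E-methyl group of the dimethyl-substituted alkene to the allylic alcohol (3R,6E)-3,7-dimethyl-1-(triisopropylsilyloxy)-3-vinyloct-6-en-8-ol F1.
- Mesylation with chloride displacement gives {[(3R,6E)-8-chloro-3,7-dimethyl-3-vinyloct-6-en-1-yl]oxy}triisopropylsilane F2.
- Activated barium (from BaI2 and lithium biphenylide) at −78 °C gives the allylbarium chloride F3, which should add to 3-methylbut-2-enal at its α-carbon with retention of alkene geometry and so deliver 14.

Step 4. The risk is insufficient enantioselection, or α-attack, at the hindered γ,γ-disubstituted terminus; since C3 is the only stereocentre, the enantiomeric purity cannot be raised later. The fallback sets out from 4 and returns at 8, using a different electrophile, nucleophile and catalyst class: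
- 4 is converted with diethyl chlorophosphate into (E)-diethyl 3-methyl-5-(triisopropylsilyloxy)pent-2-en-1-yl phosphate F4.
- F4 is coupled with bis(4-methylpent-3-en-1-yl)zinc F5 (from 5-bromo-2-methylpent-2-ene through its Grignard reagent and ZnCl2) under (CuOTf)2·C6H6 and a chiral sulfonate-bearing N-heterocyclic carbene ligand, an established enantioselective allylic substitution that forms quaternary centres.

Step 6. The risk is proton removal from C5 in place of a C7 methyl group, which would give the tertiary allylic alcohol, or a Lewis-acid-induced hydride shift to a ketone. The fallback sets out from 9 and returns at 10, making the C6–C7 bond by carbonyl addition: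
- Periodic acid (H5IO6) cleaves the epoxide to the aldehyde (R)-4-methyl-4-[2-(triisopropylsilyloxy)ethyl]hex-5-enal F6.
- Isopropenylmagnesium bromide adds to F6 to give 10 as the same epimer mixture.

Step 10. The risk is oxidation of the activated allylic C9 carbinol alongside the primary alcohol. The fallback sets out from 15 and returns at 21, removing the need for selectivity between the two alcohols:
- Dess–Martin oxidation of both hydroxyls gives the keto aldehyde (3R,6E)-3,7,11-trimethyl-9-oxo-3-vinyldodeca-6,10-dienal F7.
- The weakly basic [2,4-bis(methoxymethoxy)phenyl]titanium triisopropoxide F8 (from 19 and ClTi(OiPr)3) adds to the aldehyde only and gives (3R,6E)-1-[2,4-bis(methoxymethoxy)phenyl]-1-hydroxy-3,7,11-trimethyl-3-vinyldodeca-6,10-dien-9-one F9.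
- A second Dess–Martin oxidation gives 21.

Step 14. The risk is acid-promoted migration of the C6=C7 bond into conjugation with C9 through the dienol, or addition of methanol to the enone, before the slower para ether is cleaved. The fallback sets out from 16 (with 17 for the arene) and returns at 22, replacing acid-labile by fluoride-labile phenol protection:
- 17 is silylated (TIPSCl, imidazole) to 1-bromo-2,4-bis(triisopropylsilyloxy)benzene F10.
- Bromine–lithium exchange at −78 °C gives 2,4-bis(triisopropylsilyloxy)phenyllithium F11, whose bulky silyl groups should retard oxygen-to-carbon silyl migration.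
- Addition to 16 gives the bis-silyl diol F12 (the analogue of 20), and Dess–Martin oxidation gives the bis-silyl diketone F13 (the analogue of 21).
- HF·pyridine buffered with pyridine, which is neither basic nor strongly acidic, releases 22.

## Further compounds

F1 | step 8 | (3R,6E)-3,7-dimethyl-1-(triisopropylsilyloxy)-3-vinyloct-6-en-8-ol | C=C[C@](C)(CC/C=C(\C)CO)CCO[Si](C(C)C)(C(C)C)C(C)C
F2 | step 8 | {[(3R,6E)-8-chloro-3,7-dimethyl-3-vinyloct-6-en-1-yl]oxy}triisopropylsilane | C=C[C@](C)(CC/C=C(\C)CCl)CCO[Si](C(C)C)(C(C)C)C(C)C
F3 | step 8 | allylbarium chloride derived from F2 (barium on C8) | C=C[C@](C)(CC/C=C(\C)C[Ba]Cl)CCO[Si](C(C)C)(C(C)C)C(C)C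
F4 | step 4 | (E)-diethyl 3-methyl-5-(triisopropylsilyloxy)pent-2-en-1-yl phosphate | C/C(CCO[Si](C(C)C)(C(C)C)C(C)C)=C\COP(=O)(OCC)OCC
F5 | step 4 | bis(4-methylpent-3-en-1-yl)zinc | CC(C)=CCC[Zn]CCC=C(C)C
F6 | step 6 | (R)-4-methyl-4-[2-(triisopropylsilyloxy)ethyl]hex-5-enal | C=C[C@](C)(CCC=O)CCO[Si](C(C)C)(C(C)C)C(C)C
F7 | step 10 | (3R,6E)-3,7,11-trimethyl-9-oxo-3-vinyldodeca-6,10-dienal | C=C[C@](C)(CC/C=C(\C)CC(=O)C=C(C)C)CC=O
F8 | step 10 | [2,4-bis(methoxymethoxy)phenyl]titanium triisopropoxide | CC(C)O[Ti](OC(C)C)(OC(C)C)c1ccc(OCOC)cc1OCOC
F9 | step 10 | (3R,6E)-1-[2,4-bis(methoxymethoxy)phenyl]-1-hydroxy-3,7,11-trimethyl-3-vinyldodeca-6,10-dien-9-one (C1 epimers) | C=C[C@](C)(CC/C=C(\C)CC(=O)C=C(C)C)CC(O)c1ccc(OCOC)cc1OCOC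
F10 | step 14 | 1-bromo-2,4-bis(triisopropylsilyloxy)benzene | CC(C)[Si](Oc1ccc(Br)c(O[Si](C(C)C)(C(C)C)C(C)C)c1)(C(C)C)C(C)C
F11 | step 14 | 2,4-bis(triisopropylsilyloxy)phenyllithium | [Li]c1ccc(O[Si](C(C)C)(C(C)C)C(C)C)cc1O[Si](C(C)C)(C(C)C)C(C)C
F12 | step 14 | (3R,6E)-1-[2,4-bis(triisopropylsilyloxy)phenyl]-3,7,11-trimethyl-3-vinyldodeca-6,10-diene-1,9-diol (C1/C9 epimer mixture) | C=C[C@](C)(CC/C=C(\C)CC(O)C=C(C)C)CC(O)c1ccc(O[Si](C(C)C)(C(C)C)C(C)C)cc1O[Si](C(C)C)(C(C)C)C(C)C
F13 | step 14 | (3R,6E)-1-[2,4-bis(triisopropylsilyloxy)phenyl]-3,7,11-trimethyl-3-vinyldodeca-6,10-diene-1,9-dione | C=C[C@](C)(CC/C=C(\C)CC(=O)C=C(C)C)CC(=O)c1ccc(O[Si](C(C)C)(C(C)C)C(C)C)cc1O[Si](C(C)C)(C(C)C)C(C)C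
A1 | alternative 1 | 2-[2,4-bis(methoxymethoxy)phenyl]-2-[(R)-2,6-dimethyl-2-vinylhept-5-en-1-yl]-1,3-dithiane | C=C[C@](C)(CCC=C(C)C)CC1(SCCCS1)c1ccc(OCOC)cc1OCOC
A2 | alternative 1 | (E)-2-[2,4-bis(methoxymethoxy)phenyl]-2-(4-chloro-2-methylbut-2-en-1-yl)-1,3-dithiane | C/C(CC1(SCCCS1)c1ccc(OCOC)cc1OCOC)=C\CCl
A3 | alternative 2 | (3R,6E)-1-[2,4-bis(methoxymethoxy)phenyl]-9-(tert-butyldimethylsilyloxy)-3,7,11-trimethyl-3-vinyldodeca-6,10-dien-1-one (C9 epimers) | C=C[C@](C)(CC/C=C(\C)CC(O[Si](C)(C)C(C)(C)C)C=C(C)C)CC(=O)c1ccc(OCOC)cc1OCOC
A4 | alternative 2 | 1,3-dioxoisoindolin-2-yl (R)-4-{2-[2,4-bis(methoxymethoxy)phenyl]-2-oxoethyl}-4-methylhex-5-enoate | C=C[C@](C)(CCC(=O)ON1C(=O)c2ccccc2C1=O)CC(=O)c1ccc(OCOC)cc1OCOC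
A5 | alternative 2 | (E)-tert-butyl[(1-iodo-2,6-dimethylhepta-1,5-dien-4-yl)oxy]dimethylsilane | I/C=C(\C)CC(O[Si](C)(C)C(C)(C)C)C=C(C)C
A6 | alternative 3 | (R)-1-[2,4-bis(methoxymethoxy)phenyl]-3,7-dimethyl-3-[(E)-2-(dimethylphenylsilyl)vinyl]oct-6-en-1-one | C[Si](C)(c1ccccc1)/C=C/[C@](C)(CCC=C(C)C)CC(=O)c1ccc(OCOC)cc1OCOC
A7 | alternative 3 | (R,E)-{1-[1-(2,4-bis(methoxymethoxy)phenyl)vinyloxy]-3,7-dimethylocta-2,6-dien-1-yl}dimethyl(phenyl)silane | C=C(c1ccc(OCOC)cc1OCOC)O[C@H]([Si](C)(C)c1ccccc1)/C=C(\C)CCC=C(C)C
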